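**Retrosynthetic overview** (locants are those of the 11-oxabicyclo[8.1.0]undecane names of 9–13: C1/C10 epoxide, C2 OH, C3 isopropyl, C4 ester, C6=C7 alkene)
1. The ester goes on last by site-selective aroylation of epoxy diol 11 at C4–OH; the C2–OH beside the epoxide is the hindered one.
2. C4 comes from a 1,3-syn (Narasaka–Prasad) reduction; C2 and C3 come from a Felkin-controlled transfer hydrogenation of epoxy-1,3-dione 9 with dynamic resolution at C3.
3. The ten-membered ring comes from the eight-membered epoxy ketone 3 by a two-carbon ring expansion (silyl enol ether + bromo(isopropyl)ketene [2+2], debromination, retro-aldol), which inserts C3 and C4.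
4. The epoxide (C1, C10) comes from a catalytic asymmetric nucleophilic epoxidation of the achiral dienone 2.
5. Key step: one allylic C–H oxidation breaks the C2 symmetry of 1,5-dimethylcycloocta-1,5-diene 1, which already holds both methyl groups and both cis ring alkenes. Ring order: eight-membered ring (bought) → epoxide → cyclobutanone → ten-membered ring.

Assumption: technical 1,5-dimethylcycloocta-1,5-diene is freed from its 1,6-dimethyl isomer by fractional distillation before use.

**Step 1**
Reactants: 1 (1Z,5Z)-1,5-dimethylcycloocta-1,5-diene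
Product: 2 (2Z,6Z)-3,7-dimethylcycloocta-2,6-dien-1-one
Conditions: t-BuOOH (70% aq., 4 equiv), Rh2(C6H10NO)4 (dirhodium tetracaprolactamate, 1 mol %), ClCH2CH2Cl, 40 °C, stopped at about 60% conversion, 1 recovered
Reagents that add atoms: tert-butyl hydroperoxide, CC(C)(C)OO
Why: Doyle-type allylic C–H oxidation (tert-butylperoxyl radical chain) abstracts hydrogen from the ring CH2 next to the =CH carbon, because that gives the allyl radical with a tertiary terminus, which is oxygenated at its secondary end and collapses to the β-methyl enone (the valencene-to-nootkatone pattern); the two alkenes of 1 are homotopic, so the first oxidation gives one achiral enone and breaks the C2 symmetry, and no stereocentre is formed.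

**Step 2**
Reactants: 2 (2Z,6Z)-3,7-dimethylcycloocta-2,6-dien-1-one
Product: 3 (1R,4Z,8R)-4,8-dimethyl-9-oxabicyclo[6.1.0]non-4-en-2-one
Conditions: 9-amino-9-deoxy-epi-quinidine (10 mol %), CF3CO2H (20 mol %), 50% aq. H2O2 (1.5 equiv), dioxane, 35 °C
Reagents that add atoms: hydrogen peroxide, OO
Why: Iminium-catalysed Weitz–Scheffer (nucleophilic) epoxidation touches only the electron-poor enone alkene, and the chiral primary-amine salt delivers hydroperoxide to one face of the iminium ion, which sets C1 and C8 (the two epoxide carbons of the target) with the cis ring fusion dictated by the Z-enone; the facial sense is assigned by analogy with simpler cyclic enones, and the quinine-derived pseudo-enantiomer would give ent-3.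

**Step 3**
Reactants: 3 (1R,4Z,8R)-4,8-dimethyl-9-oxabicyclo[6.1.0]non-4-en-2-one
Product: 4 {[(1R,2E,4Z,8R)-4,8-dimethyl-9-oxabicyclo[6.1.0]nona-2,4-dien-2-yl]oxy}trimethylsilane
Conditions: LiN(i-Pr)2, THF, −78 °C; Me3SiCl; non-aqueous work-up (pentane)
Reagents that add atoms: chlorotrimethylsilane, C[Si](C)(C)Cl
Why: Kinetic enolisation at the only enolisable α-carbon (C3, which is also allylic) followed by O-silylation gives the 2-silyloxy diene, and no new stereocentre is formed.

**Step 4**
Reactants: 4 {[(1R,2E,4Z,8R)-4,8-dimethyl-9-oxabicyclo[6.1.0]nona-2,4-dien-2-yl]oxy}trimethylsilane; 5 2-bromo-3-methylbutanoyl bromide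
Product: 7 3-bromo-6,10-dimethyl-3-(propan-2-yl)-2-[(trimethylsilyl)oxy]-11-oxatricyclo[8.1.0.0(2,5)]undec-6-en-4-one (1R,6Z,10R; cis-fused cyclobutanone; both C3 epimers), via bromo(propan-2-yl)ketene 6 (not isolated)
Conditions: Et3N (syringe pump), hexane–Et2O, 0 → 25 °C
Reagents that add atoms: none
Why: Dehydrobromination of 5 gives bromo(isopropyl)ketene, which adds to the electron-rich enol ether in a thermal ketene–alkene [2+2] cycloaddition, the enol ether β-carbon bonding to the ketene carbonyl carbon and the ketene approaching anti to the epoxide oxygen; the new stereocentres (cis ring fusion, C3) are erased or reset in steps 5 and 6.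

**Step 5**
Reactants: 7 3-bromo-6,10-dimethyl-3-(propan-2-yl)-2-[(trimethylsilyl)oxy]-11-oxatricyclo[8.1.0.0(2,5)]undec-6-en-4-one
Product: 9 (1R,6Z,10R)-6,10-dimethyl-3-(propan-2-yl)-11-oxabicyclo[8.1.0]undec-6-ene-2,4-dione, via debrominated silyloxycyclobutanone 8 (not isolated)
Conditions: Zn dust, NH4Cl, MeOH–THF, 0 °C; filter; then Bu4NF/AcOH (1:1), THF, −20 °C
Reagents that add atoms: none
Why: Zinc removes the α-bromine, fluoride frees the cyclobutanol alkoxide, and a strain-driven retro-aldol fragmentation of the ring-fusion bond (the cleavage that gives the allyl-conjugated dienolate) enlarges the ring by two carbons, as in the known dichloroketene route from cycloalkanone silyl enol ethers to ring-expanded 1,3-diones; buffered kinetic α-protonation keeps the C6=C7 alkene out of conjugation, and C3 stays epimerisable between the two carbonyls.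

**Step 6**
Reactants: 9 (1R,6Z,10R)-6,10-dimethyl-3-(propan-2-yl)-11-oxabicyclo[8.1.0]undec-6-ene-2,4-dione
Product: 10 (1S,2R,3S,6Z,10R)-2-hydroxy-6,10-dimethyl-3-(propan-2-yl)-11-oxabicyclo[8.1.0]undec-6-en-4-one
Conditions: RuCl(p-cymene)(TsNCH2CH2NH2) (2 mol %), HCO2H–Et3N (1:1), CH2Cl2, 25 °C
Reagents that add atoms: none
Why: Proposed new method: a Noyori–Ikariya transfer hydrogenation with dynamic kinetic resolution on a macrocyclic epoxy-1,3-dione, in which the non-chelating outer-sphere Ru–H reduces the more electrophilic α-oxygenated C2 carbonyl, Felkin–Anh attack anti to the epoxide C–O bond gives the threo epoxy alcohol (C2), and, because C3 epimerises fast through the enol in the amine buffer, only the epimer that also turns its hydrogen toward the incoming hydride (OH anti to isopropyl) is consumed, which sets C3; the closest known reaction types are the transfer-hydrogenative dynamic resolution of acyclic 2-alkyl-1,3-diketones and the Felkin-selective reduction of α,β-epoxy ketones by non-chelating hydride donors.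

**Step 7**
Reactants: 10 (1S,2R,3S,6Z,10R)-2-hydroxy-6,10-dimethyl-3-(propan-2-yl)-11-oxabicyclo[8.1.0]undec-6-en-4-one
Product: 11 (1S,2R,3R,4R,6Z,10R)-6,10-dimethyl-3-(propan-2-yl)-11-oxabicyclo[8.1.0]undec-6-ene-2,4-diol
Conditions: Et2BOMe, THF–MeOH (4:1), −78 °C; NaBH4; MeOH co-evaporation (no peroxide work-up)
Reagents that add atoms: none
Why: In the Narasaka–Prasad reduction the diethylboron chelate of the β-hydroxy ketone takes hydride by external axial delivery, which gives the 1,3-syn diol and so sets C4 from C2 (the C3 descriptor changes from S to R only through the priority rules).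

**Step 8**
Reactants: 11 (1S,2R,3R,4R,6Z,10R)-6,10-dimethyl-3-(propan-2-yl)-11-oxabicyclo[8.1.0]undec-6-ene-2,4-diol; 12 3,4,5-trimethoxybenzoyl chloride
Product: 13 (1S,2R,3S,4R,6Z,10R)-2-hydroxy-6,10-dimethyl-3-(propan-2-yl)-11-oxabicyclo[8.1.0]undec-6-en-4-yl 3,4,5-trimethoxybenzoate
Conditions: 12 (1.05 equiv), 2,4,6-collidine, CH2Cl2, −40 → 0 °C
Reagents that add atoms: none
Why: Site-selective acylation: the C2 hydroxyl is flanked by the epoxide and the isopropyl-bearing carbon and is deactivated inductively and by hydrogen bonding to the epoxide oxygen, so one equivalent of acid chloride at low temperature esterifies the less hindered C4 hydroxyl, and no stereocentre is touched.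

**Compound list**
1 | (1Z,5Z)-1,5-dimethylcycloocta-1,5-diene | C/C1=C/CC/C(C)=C\CC1 | starting material
2 | (2Z,6Z)-3,7-dimethylcycloocta-2,6-dien-1-one | O=C1\C=C(C)/CC\C=C(C)/C1 | intermediate
3 | (1R,4Z,8R)-4,8-dimethyl-9-oxabicyclo[6.1.0]non-4-en-2-one | O=C1C/C(C)=C\CC[C@@]2(C)O[C@H]21 | intermediate
4 | {[(1R,2E,4Z,8R)-4,8-dimethyl-9-oxabicyclo[6.1.0]nona-2,4-dien-2-yl]oxy}trimethylsilane | C[Si](C)(C)O/C1=C/C(C)=C\CC[C@@]2(C)O[C@H]21 | intermediate
5 | 2-bromo-3-methylbutanoyl bromide (racemic) | CC(C)C(Br)C(Br)=O | starting material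
6 | bromo(propan-2-yl)ketene (2-bromo-3-methylbut-1-en-1-one) | CC(C)C(Br)=C=O | intermediate (not isolated)
7 | 3-bromo-6,10-dimethyl-3-(propan-2-yl)-2-[(trimethylsilyl)oxy]-11-oxatricyclo[8.1.0.0(2,5)]undec-6-en-4-one; 1R,6Z,10R; cyclobutanone cis-fused, OSiMe3 at C2 and H at C5 on the face of the epoxide oxygen; both C3 epimers | CC(C)C1(Br)C(=O)[C@@H]2/C(C)=C\CC[C@@]3(C)O[C@H]3[C@]12O[Si](C)(C)C | intermediate
8 | 6,10-dimethyl-3-(propan-2-yl)-2-[(trimethylsilyl)oxy]-11-oxatricyclo[8.1.0.0(2,5)]undec-6-en-4-one; same configuration as 7, C3 unassigned | CC(C)C1C(=O)[C@@H]2/C(C)=C\CC[C@@]3(C)O[C@H]3[C@]12O[Si](C)(C)C | intermediate (not isolated)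
9 | (1R,6Z,10R)-6,10-dimethyl-3-(propan-2-yl)-11-oxabicyclo[8.1.0]undec-6-ene-2,4-dione (C3 epimerisable) | CC(C)C1C(=O)C/C(C)=C\CC[C@@]2(C)O[C@H]2C1=O | intermediate
10 | (1S,2R,3S,6Z,10R)-2-hydroxy-6,10-dimethyl-3-(propan-2-yl)-11-oxabicyclo[8.1.0]undec-6-en-4-one | CC(C)[C@@H]1C(=O)C/C(C)=C\CC[C@@]2(C)O[C@H]2[C@@H]1O | intermediate
11 | (1S,2R,3R,4R,6Z,10R)-6,10-dimethyl-3-(propan-2-yl)-11-oxabicyclo[8.1.0]undec-6-ene-2,4-diol | CC(C)[C@@H]1[C@H](O)C/C(C)=C\CC[C@@]2(C)O[C@H]2[C@@H]1O | intermediate
12 | 3,4,5-trimethoxybenzoyl chloride | COc1cc(C(=O)Cl)cc(OC)c1OC | starting material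
13 | (1S,2R,3S,4R,6Z,10R)-2-hydroxy-6,10-dimethyl-3-(propan-2-yl)-11-oxabicyclo[8.1.0]undec-6-en-4-yl 3,4,5-trimethoxybenzoate | COc1cc(C(=O)O[C@@H]2C/C(C)=C\CC[C@@]3(C)O[C@H]3[C@H](O)[C@@H]2C(C)C)cc(OC)c1OC | target

**Step count and risks**
Total steps: 8. Longest linear sequence: 8 (steps 1–8 from 1).

The three steps most likely to fail:

Step 6 (chemoselectivity between the two carbonyls, threo selectivity and the C3 resolution all rest on substrate control in a flexible ten-membered ring). The fallback sets out from 9 and comes back at 10. It replaces substrate control by enzyme control: a ketoreductase picked from a screening panel for the 2R alcohol, with NADP+, glucose and glucose dehydrogenase in phosphate buffer (pH 7)–DMSO at 30 °C, reduces the C2 carbonyl while C3 epimerises in the buffer, so the enzyme pocket and not the epoxide decides the face and the C3 epimer. It passes through no compound outside the list: none F0.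

Step 1 (regioselectivity between the two kinds of allylic CH2, over-oxidation, and drift of the remaining alkene into conjugation). The fallback sets out from 1 and comes back at 2. It replaces the C–H oxidation by an epoxide-based oxygen transposition. mCPBA (0.9 equiv, NaHCO3, CH2Cl2, 0 °C) gives the monoepoxide rac-(1R,4Z,8S)-1,5-dimethyl-9-oxabicyclo[6.1.0]non-4-ene F1. Sodium phenylselenide ((PhSe)2, NaBH4, EtOH) opens it at the secondary carbon to rac-(1R,2R,5Z)-1,5-dimethyl-2-(phenylselanyl)cyclooct-5-en-1-ol F2. H2O2 oxidation and selenoxide syn-elimination, which can only run away from the quaternary carbinol carbon, give the tertiary allylic alcohol rac-(2Z,5Z)-1,5-dimethylcycloocta-2,5-dien-1-ol F3. Pyridinium chlorochromate (C5H5NH)[CrO3Cl] in CH2Cl2 then brings about the Babler–Dauben oxidative 1,3-transposition to 2.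

Step 8 (discrimination between two secondary hydroxyls, with possible acyl migration). The fallback sets out from 10 and comes back at 13. It differentiates the oxygens by a protecting group instead of by reactivity and skips step 7. The only hydroxyl of 10 is silylated (t-BuMe2SiOTf, 2,6-lutidine, CH2Cl2, −78 °C) to (1S,2R,3S,6Z,10R)-2-[(tert-butyldimethylsilyl)oxy]-6,10-dimethyl-3-(propan-2-yl)-11-oxabicyclo[8.1.0]undec-6-en-4-one F4. A reagent-controlled Corey–Bakshi–Shibata reduction ((S)-2-methyl-CBS-oxazaborolidine, BH3·SMe2, THF, −30 °C; branched C3 side as the large group, hydride anti to isopropyl) gives (1S,2R,3R,4R,6Z,10R)-2-[(tert-butyldimethylsilyl)oxy]-6,10-dimethyl-3-(propan-2-yl)-11-oxabicyclo[8.1.0]undec-6-en-4-ol F5. The single free hydroxyl is acylated with 12 (pyridine, DMAP, CH2Cl2, 0 °C) to (1S,2R,3R,4R,6Z,10R)-2-[(tert-butyldimethylsilyl)oxy]-6,10-dimethyl-3-(propan-2-yl)-11-oxabicyclo[8.1.0]undec-6-en-4-yl 3,4,5-trimethoxybenzoate F6. HF·pyridine buffered with pyridine (THF, 0 °C) removes the silyl group and gives 13.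

**Further compounds**
F0 | step 6 | none | none
F1 | step 1 | rac-(1R,4Z,8S)-1,5-dimethyl-9-oxabicyclo[6.1.0]non-4-ene | C/C1=C/CC[C@@]2(C)O[C@H]2CC1
F2 | step 1 | rac-(1R,2R,5Z)-1,5-dimethyl-2-(phenylselanyl)cyclooct-5-en-1-ol | C/C1=C/CC[C@@](C)(O)[C@H]([Se]c2ccccc2)CC1
F3 | step 1 | rac-(2Z,5Z)-1,5-dimethylcycloocta-2,5-dien-1-ol | C/C1=C/CCC(C)(O)/C=C\C1
F4 | step 8 | (1S,2R,3S,6Z,10R)-2-[(tert-butyldimethylsilyl)oxy]-6,10-dimethyl-3-(propan-2-yl)-11-oxabicyclo[8.1.0]undec-6-en-4-one | CC(C)[C@@H]1C(=O)C/C(C)=C\CC[C@@]2(C)O[C@H]2[C@@H]1O[Si](C)(C)C(C)(C)C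
F5 | step 8 | (1S,2R,3R,4R,6Z,10R)-2-[(tert-butyldimethylsilyl)oxy]-6,10-dimethyl-3-(propan-2-yl)-11-oxabicyclo[8.1.0]undec-6-en-4-ol | CC(C)[C@@H]1[C@H](O)C/C(C)=C\CC[C@@]2(C)O[C@H]2[C@@H]1O[Si](C)(C)C(C)(C)C
F6 | step 8 | (1S,2R,3R,4R,6Z,10R)-2-[(tert-butyldimethylsilyl)oxy]-6,10-dimethyl-3-(propan-2-yl)-11-oxabicyclo[8.1.0]undec-6-en-4-yl 3,4,5-trimethoxybenzoate | COc1cc(C(=O)O[C@@H]2C/C(C)=C\CC[C@@]3(C)O[C@H]3[C@H](O[Si](C)(C)C(C)(C)C)[C@@H]2C(C)C)cc(OC)c1OC
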